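**Assumption:** the target has no stereocentre and no stable chiral axis (the diaryl ether rotates freely), so it is achiral and no stereochemical step is needed. 1-Nitro-3-phenoxybenzene is taken as a catalogue compound.

**Retrosynthetic overview**
1. 7 ⇐ 5: the middle bromine comes last, by Sandmeyer replacement of an NH2 group.
2. 5 ⇐ 4: that same NH2 first places the two flanking bromines (ortho,ortho-dibromination).
3. 4 ⇐ 2 (key step): a Bamberger rearrangement in methanol turns NO2 into NH2 and, in the same operation, puts OMe on the para C–H (C–H methoxylation by nitrenium umpolung).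
4. 2 ⇐ 1: the two ring-B bromines by SEAr on 3-nitrodiphenyl ether, while NO2 keeps ring A silent.
5. No ring is formed and no aryl–O coupling (Ullmann/SNAr/iodonium, the usual first disconnection) is used: both rings and the ether oxygen are bought in 1, and one nitrogen atom acts as a traceless linchpin.

**Route**

Step 1
Reactants: 1 1-nitro-3-phenoxybenzene
Product: 2 2,4-dibromo-1-(3-nitrophenoxy)benzene
Conditions: Br2 (2.2 equiv), Fe powder (5 mol %), CH2Cl2, 0 °C → 40 °C
Reagents that add atoms: bromine, BrBr
Why: Electrophilic aromatic bromination (SEAr), in which the nitro group deactivates its own ring so that both bromines enter the phenoxy ring, first para and then ortho to the ether oxygen, which also removes ring B as a competing nucleophile for the next step.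

Step 2
Reactants: 2 2,4-dibromo-1-(3-nitrophenoxy)benzene
Product: 4 3-(2,4-dibromophenoxy)-4-methoxyaniline, via arylhydroxylamine 3 (not isolated)
Conditions: Zn dust (2.2 equiv), NH4Cl, MeOH/THF, 0–10 °C; filter; then conc. H2SO4, MeOH, 0 → 65 °C
Reagents that add atoms: methanol, CO
Why: Zn/NH4Cl stops the nitro reduction at the N-arylhydroxylamine, whose O-protonated form loses water to an aryl nitrenium (iminocyclohexadienyl) cation that methanol captures at the carbon para to nitrogen before re-aromatisation, i.e. a Bamberger rearrangement run in methanol, which is known to give p-alkoxyanilines and tolerates aryl bromides and the diaryl ether.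

Step 3
Reactants: 4 3-(2,4-dibromophenoxy)-4-methoxyaniline
Product: 5 2,6-dibromo-3-(2,4-dibromophenoxy)-4-methoxyaniline
Conditions: NBS (2.05 equiv), MeCN, 0 °C → rt
Reagents that add atoms: N-bromosuccinimide, O=C1CCC(=O)N1Br
Why: SEAr bromination governed by the free NH2 group, by far the strongest donor, which takes exactly two bromines at its two ortho positions (its para position is blocked by OMe) and leaves the C–H ortho to OMe and the deactivated dibromophenoxy ring untouched.

Step 4
Reactants: 5 2,6-dibromo-3-(2,4-dibromophenoxy)-4-methoxyaniline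
Product: 7 1,2,3-tribromo-4-(2,4-dibromophenoxy)-5-methoxybenzene, via arenediazonium bromide 6 (not isolated)
Conditions: t-BuONO (1.5 equiv), CuBr2 (1.2 equiv), MeCN, 0 → 60 °C
Reagents that add atoms: copper(II) bromide, [Cu+2].[Br-].[Br-]
Why: Sandmeyer bromination in its non-aqueous (Doyle) form, where tert-butyl nitrite diazotises the weakly basic 2,6-dibromoaniline and copper bromide replaces N2 by bromine at the carbon that carried nitrogen, so the 3,4,5-tribromo pattern is fixed by construction and the aryl radical (meta to the ether) cannot cyclise onto ring B.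

**Compound list**
1 | 1-nitro-3-phenoxybenzene (3-nitrodiphenyl ether) | O=[N+]([O-])c1cccc(Oc2ccccc2)c1 | starting material
2 | 2,4-dibromo-1-(3-nitrophenoxy)benzene | O=[N+]([O-])c1cccc(Oc2ccc(Br)cc2Br)c1 | intermediate
3 | N-[3-(2,4-dibromophenoxy)phenyl]hydroxylamine | ONc1cccc(Oc2ccc(Br)cc2Br)c1 | intermediate
4 | 3-(2,4-dibromophenoxy)-4-methoxyaniline | COc1ccc(N)cc1Oc1ccc(Br)cc1Br | intermediate
5 | 2,6-dibromo-3-(2,4-dibromophenoxy)-4-methoxyaniline | COc1cc(Br)c(N)c(Br)c1Oc1ccc(Br)cc1Br | intermediate
6 | 2,6-dibromo-3-(2,4-dibromophenoxy)-4-methoxybenzenediazonium bromide | COc1cc(Br)c([N+]#N)c(Br)c1Oc1ccc(Br)cc1Br.[Br-] | intermediate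
7 | 1,2,3-tribromo-4-(2,4-dibromophenoxy)-5-methoxybenzene (= 3,4,5-tribromo-2-(2,4-dibromophenoxy)anisole) | COc1cc(Br)c(Br)c(Br)c1Oc1ccc(Br)cc1Br | target

**Total step count:** 4. **Longest linear sequence:** 4.

**Three steps most likely to fail, with fallbacks**

Step 2 (Bamberger methoxylation) is the riskiest. Methanol may also attack ortho to nitrogen (para to the aryloxy group), and over-reduction to the aniline or azoxy formation can lower the yield. The fallback sets out from 2 and comes back at 4. It drops the nitrenium cation and uses the nitro group as the activator for a vicarious nucleophilic substitution of hydrogen. Compound 2 with cumene hydroperoxide and t-BuOK in liquid NH3/THF at −33 °C adds the hydroperoxide anion para to NO2; base-induced loss of cumyl alkoxide gives 2-(2,4-dibromophenoxy)-4-nitrophenol F1. MeI/K2CO3 in DMF gives 2,4-dibromo-1-(2-methoxy-5-nitrophenoxy)benzene F2. Fe/NH4Cl in EtOH/H2O at 80 °C reduces F2 to 4.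

Step 4 (Sandmeyer on a hindered, weakly basic 2,6-dibromoaniline) may give hydrodediazoniation (Ar–H) or incomplete diazotisation under copper/radical conditions. The fallback sets out from 5 and comes back at 7. It replaces the copper/aryl-radical C–Br formation by an ionic cleavage of an isolable triazene. Compound 5 is diazotised with t-BuONO and HBr/AcOH in MeCN at 0 °C to 6, which is quenched into pyrrolidine/K2CO3 to give (E)-1-{[2,6-dibromo-3-(2,4-dibromophenoxy)-4-methoxyphenyl]diazenyl}pyrrolidine F3. After purification, F3 with TMSBr in MeCN at 60 °C gives 7.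

Step 1 (double bromination of ring B) may stall at the monobromide or run on to a third bromine, giving mixtures that are hard to separate. The fallback sets out from 1 and comes back at 7. It leaves ring B bare and brominates it last, when ring A carries three bromines and is the less reactive ring. Compound 1 is taken through the same Zn/NH4Cl then H2SO4/MeOH sequence, through N-(3-phenoxyphenyl)hydroxylamine F4, to 4-methoxy-3-phenoxyaniline F5. NBS (2.0 equiv, MeCN, −20 °C) gives 2,6-dibromo-4-methoxy-3-phenoxyaniline F6. t-BuONO/CuBr2 in MeCN converts F6, through 2,6-dibromo-4-methoxy-3-phenoxybenzenediazonium bromide F7, into 1,2,3-tribromo-5-methoxy-4-phenoxybenzene F8. Br2 (2.2 equiv) with catalytic Fe in CH2Cl2 then places the para and ortho bromines on the phenoxy ring to give 7.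

**Further compounds**
F1 | step 2 | 2-(2,4-dibromophenoxy)-4-nitrophenol | Oc1ccc(cc1Oc1ccc(Br)cc1Br)[N+](=O)[O-]
F2 | step 2 | 2,4-dibromo-1-(2-methoxy-5-nitrophenoxy)benzene | COc1ccc(cc1Oc1ccc(Br)cc1Br)[N+](=O)[O-]
F3 | step 4 | (E)-1-{[2,6-dibromo-3-(2,4-dibromophenoxy)-4-methoxyphenyl]diazenyl}pyrrolidine | COc1cc(Br)c(/N=N/N2CCCC2)c(Br)c1Oc1ccc(Br)cc1Br
F4 | step 1 | N-(3-phenoxyphenyl)hydroxylamine | ONc1cccc(Oc2ccccc2)c1
F5 | step 1 | 4-methoxy-3-phenoxyaniline | COc1ccc(N)cc1Oc1ccccc1
F6 | step 1 | 2,6-dibromo-4-methoxy-3-phenoxyaniline | COc1cc(Br)c(N)c(Br)c1Oc1ccccc1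
F7 | step 1 | 2,6-dibromo-4-methoxy-3-phenoxybenzenediazonium bromide | COc1cc(Br)c([N+]#N)c(Br)c1Oc1ccccc1.[Br-]
F8 | step 1 | 1,2,3-tribromo-5-methoxy-4-phenoxybenzene | COc1cc(Br)c(Br)c(Br)c1Oc1ccccc1
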